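At 2.5 h, the time asked of theta and epsilon, the earlier runs have their last rows too, so we can set flasks side by side at one time of reading.

- the winner by share of target in all that became target or side product; "neither" if no more than 2 percentage points parts them (theta / epsilon / neither)
- share of target in all that became target or side product, theta
- share of target in all that became target or side product, epsilon

| flask | substrate | partner | protic impurity | temperature | remark | time |
|---|---|---|---|---|---|---|
| amber | 29 mM | 19 mM | 29 mM | 15 °C | run made earlier |  |
| violet | 29 mM | 44 mM | 29 mM | 28 °C | run made earlier |  |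
| theta | 29 mM | 29.0 mM | 29.0 mM | 20 °C |  | 2.5 h |
| epsilon | 29 mM | 29.0 mM | 29.0 mM | 35 °C |  | 2.5 h |

| run | time / h | target / % | side product / % |
|---|---|---|---|
| amber | 0.200 | 2.0 | 0.3 |
| amber | 0.333 | 3.2 | 0.2 |
| amber | 0.500 | 3.7 | 1.1 |
| amber | 0.833 | 2.8 | 0.8 |
| amber | 1.50 | 4.9 | 1.9 |
| amber | 2.50 | 5.3 | 3.3 |
| violet | 0.417 | 11.6 | 5.2 |
| violet | 0.833 | 14.4 | 13.2 |
| violet | 1.33 | 15.3 | 20.6 |
| violet | 1.50 | 15.7 | 23.9 |
| violet | 2.00 | 15.7 | 29.9 |
| violet | 2.50 | 16.3 | 37.4 |

(readings scatter by 0.5 percentage points)



Read down violet first: from 0.833 h to 2.50 h target goes from 14.4% to 16.3% of the charge while side product goes from 13.2% to 37.4%, so the side-to-target ratio climbs from 0.917 to 2.29 and belongs to its time. Hence we read across the last rows: amber, at 15 °C, reads 3.3% of side product against 5.3% of target, a ratio as read, with the scatter of both readings in it, of 0.623. A ratio r gives the share asked, the selectivity, as one over one plus r, which is 61.6% for amber and 30.4% for violet at 28 °C.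

Our own reckoning lets the ratio grow by one constant factor per degree and leaves partner out, though partner rose between these runs as well. That gives 1.03 for theta, a share of 49.3%, and 4.63 for epsilon, a share of 17.8%; this is the expected ratio of side product to target at epsilon's temperature and time of reading, with partner left out. We therefore name theta, since its ratio is lower than epsilon's.

The forecast names theta, with 49% for theta and 23% for epsilon, the latter higher than ours, and it warns that “temperature and partner are confounded across the two runs”.

The flask gives theta as the winner, with 49.4% against 24.7% for epsilon.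

    substrate ⇌ intermediate A (K = 1.30, k = 0.00106 s⁻¹, Ea = 86.0 kJ mol⁻¹, ΔH = −54.0 kJ mol⁻¹)
    substrate + partner → target (k = 0.00315 M⁻¹ s⁻¹, Ea = 67.0 kJ mol⁻¹)
    substrate + partner → intermediate B (k = 0.0183 M⁻¹ s⁻¹, Ea = 44.0 kJ mol⁻¹)
    intermediate B ⇌ intermediate C (K = 2.20, k = 5.27 × 10⁻⁴ s⁻¹, Ea = 97.0 kJ mol⁻¹, ΔH = −37.0 kJ mol⁻¹)
    intermediate B → side product (k = 6.91 × 10⁻⁵ s⁻¹, Ea = 100 kJ mol⁻¹)
    partner + protic impurity → quenched reagent (k = 7.43 × 10⁻⁴ M⁻¹ s⁻¹, Ea = 65.0 kJ mol⁻¹)
    (constants at 20 °C)

Epsilon stands at 55.2% of side product against 18.1% of target, a ratio of 3.05, lower than the 4.63 we carried. The neighbour of epsilon charged with 7.2 mM of partner, a quarter of epsilon's charge, keeps temperature and time, so our ratio, with partner left out, is unchanged at 4.63 and gives that neighbour 17.8%, while epsilon's own ratio gives it 24.7%. That neighbour stands at 15.5% of side product against 4.93% of target, a ratio of 3.14, and a share of 24.1%, with partner down to 0.0156% of its charge.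

(The earlier runs and the new flask were computed for an exercise; the scatter is artificial.)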